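**Plan**
- Retrosynthetic cuts, in order: the C2–C3 epoxide oxygen (back to an E-alkene); C4–C5 (ten-membered ring, alkenylstannane plus allylic acetate); C8–C17 (γ-lactone, reductive aldol of a C7 acrylate onto a C8 ketone); C8–C9 (acyl–alkynyl coupling with a C5–C8/C16 diyne); C1–C10 (retro-Claisen to a δ-lactone); the lactone chain at C12–C13 (vinylogous aldol).
- Enabling feature: in the cyclohexenone ring (C1, C10–C14) the array C9–C10–C1–C14=C13 is a γ,δ-unsaturated carbonyl once C9 is a carboxyl. The ring bond C1–C10 is therefore the product bond of a [3,3] shift of the ketene acetal of a δ-lactone (ring O–C9–C10–C11–C12–C13) that carries the alkenyl group C14=C1(Me)–C2 on C13.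
- Forward order: Z,E-dienal → δ-lactone (temporary ring) → six-membered carbocycle (key step) → C9 side chain → γ-lactone → C12 ketone → ten-membered ring → epoxide.
- Stereochemistry: C13 (catalytic vinylogous aldol) and C11 (Sharpless epoxidation) are set by reagent control and relayed to C10 and C1 through the boat Claisen transition state. C9 comes from Noyori transfer hydrogenation, C7 from matched Sharpless epoxidation followed by SN2 opening, C8 and C17 from the reductive aldol, the C5=C6 geometry from trans-hydrostannation, and C2/C3 from peripheral epoxidation.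

Key step: step 11

Assumption: compounds 1, 3, 7 and 17 and all reagents are taken as commercial; atom labels C1–C20 follow briarane numbering of the target (C1 = quaternary ring-fusion carbon, C10 = its CH neighbour, C15/C20 = methyls on C1/C11, C16 = acetoxymethyl carbon, C17–C19 = lactone carbons).

**Step 1**
Reactants: 1 but-2-yn-1-ol
Product: 2 (Z)-3-iodobut-2-en-1-ol
Conditions: NaAlH2(OCH2CH2OMe)2, Et2O, 0 → 23 °C; then I2, −78 °C
Reagents that add atoms: iodine, II
Why: Hydroxyl-directed trans-hydroalumination of the propargylic alcohol puts aluminium on C3 and iodinolysis with retention should give the Z iodide, so the methyl group (future Me-15) ends trans to the carbinol carbon (future C13).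

**Step 2**
Reactants: 3 (E)-3-(tributylstannyl)prop-2-en-1-ol
Product: 4 (E)-tributyl[3-(4-methoxybenzyloxy)prop-1-enyl]stannane
Conditions: NaH, 4-MeOC6H4CH2Cl, Bu4NI (cat.), THF, 0 → 23 °C
Reagents that add atoms: 4-methoxybenzyl chloride, COc1ccc(CCl)cc1
Why: Williamson etherification of the alkoxide; the alkenyl–tin bond is inert to NaH.

**Step 3**
Reactants: 2 (Z)-3-iodobut-2-en-1-ol; 4 (E)-tributyl[3-(4-methoxybenzyloxy)prop-1-enyl]stannane
Product: 5 (2Z,4E)-6-(4-methoxybenzyloxy)-3-methylhexa-2,4-dien-1-ol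
Conditions: PdCl2(MeCN)2 (5 mol%), DMF, 23 °C
Reagents that add atoms: none
Why: Stille coupling proceeds with retention at both sp2 carbons, which should give the (2Z,4E)-diene in which C2 is cis to C13 across C14=C1.

**Step 4**
Reactants: 5 (2Z,4E)-6-(4-methoxybenzyloxy)-3-methylhexa-2,4-dien-1-ol
Product: 6 (2Z,4E)-6-(4-methoxybenzyloxy)-3-methylhexa-2,4-dienal
Conditions: MnO2, CH2Cl2, 23 °C, dark
Reagents that add atoms: none
Why: Heterogeneous MnO2 oxidation of an allylic alcohol is neutral and should keep the Z geometry of the enal.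

**Step 5**
Reactants: 7 methyl 3-methylbut-2-enoate
Product: 8 tert-butyl[(1-methoxy-3-methylbuta-1,3-dienyl)oxy]dimethylsilane
Conditions: LiN(i-Pr)2, THF/DMPU, −78 °C; t-BuMe2SiCl
Reagents that add atoms: tert-butyldimethylsilyl chloride, CC(C)(C)[Si](C)(C)Cl
Why: Kinetic γ-deprotonation of the senecioate and O-silylation give the vinylogous silyl ketene acetal.

**Step 6**
Reactants: 6 (2Z,4E)-6-(4-methoxybenzyloxy)-3-methylhexa-2,4-dienal; 8 tert-butyl[(1-methoxy-3-methylbuta-1,3-dienyl)oxy]dimethylsilane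
Product: 9 methyl (2E,5R,6Z,8E)-5-hydroxy-10-(4-methoxybenzyloxy)-3,7-dimethyldeca-2,6,8-trienoate
Conditions: SiCl4, chiral Denmark bisphosphoramide (5 mol%, the enantiomer that shields the Si face of the aldehyde), i-Pr2NEt (10 mol%), CH2Cl2, −78 °C; aq. KF/NaHCO3
Reagents that add atoms: none
Why: Lewis-base-activated SiCl4 vinylogous Mukaiyama aldol (Denmark type): γ-attack on the Re face of the enal under catalyst control should set C13 as R and give the E-enoate.

**Step 7**
Reactants: 9 methyl (2E,5R,6Z,8E)-5-hydroxy-10-(4-methoxybenzyloxy)-3,7-dimethyldeca-2,6,8-trienoate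
Product: 10 (2E,5R,6Z,8E)-10-(4-methoxybenzyloxy)-3,7-dimethyldeca-2,6,8-triene-1,5-diol
Conditions: i-Bu2AlH (3.5 equiv), CH2Cl2, −78 → 0 °C
Reagents that add atoms: none
Why: Hydride reduction of the ester to the primary allylic alcohol; the alkenes and the benzyl ether are untouched.

**Step 8**
Reactants: 10 (2E,5R,6Z,8E)-10-(4-methoxybenzyloxy)-3,7-dimethyldeca-2,6,8-triene-1,5-diol
Product: 11 [(2R,3R)-3-[(2R,3Z,5E)-2-hydroxy-7-(4-methoxybenzyloxy)-4-methylhepta-3,5-dienyl]-3-methyloxiran-2-yl]methanol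
Conditions: Ti(Oi-Pr)4 (10 mol%), D-(−)-diethyl tartrate (12 mol%), t-BuOOH (1.1 equiv), 4 Å MS, CH2Cl2, −25 °C
Reagents that add atoms: tert-butyl hydroperoxide, CC(C)(C)OO
Why: Katsuki–Sharpless epoxidation under reagent control (D-tartrate, by analogy with geraniol) should give the (2R,3R)-epoxide and so set C11; the primary E-allylic alcohol is expected to react much faster than the encumbered Z-dienyl secondary carbinol.

**Step 9**
Reactants: 11 [(2R,3R)-3-[(2R,3Z,5E)-2-hydroxy-7-(4-methoxybenzyloxy)-4-methylhepta-3,5-dienyl]-3-methyloxiran-2-yl]methanol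
Product: 12 (3S,5R,6Z,8E)-10-(4-methoxybenzyloxy)-3,7-dimethyldeca-6,8-diene-1,3,5-triol
Conditions: NaAlH2(OCH2CH2OMe)2, THF, 0 °C
Reagents that add atoms: none
Why: The alkoxyaluminate delivers hydride intramolecularly to C2 of the 2,3-epoxy alcohol (C10), which leaves the tertiary C11–O bond and its configuration intact (1,3-diol formation).

**Step 10**
Reactants: 12 (3S,5R,6Z,8E)-10-(4-methoxybenzyloxy)-3,7-dimethyldeca-6,8-diene-1,3,5-triol
Product: 13 (4R,6R)-4-hydroxy-6-[(1Z,3E)-5-(4-methoxybenzyloxy)-2-methylpenta-1,3-dienyl]-4-methyltetrahydropyran-2-one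
Conditions: TEMPO (20 mol%), PhI(OAc)2 (2.5 equiv), CH2Cl2, 23 °C
Reagents that add atoms: none
Why: Oxoammonium oxidation is selective for the primary alcohol; the aldehyde is trapped by the C13 hydroxyl as a six-membered lactol, which is oxidised on to the δ-lactone with 4-OH cis to the 6-alkenyl group.

**Step 11**
Reactants: 13 (4R,6R)-4-hydroxy-6-[(1Z,3E)-5-(4-methoxybenzyloxy)-2-methylpenta-1,3-dienyl]-4-methyltetrahydropyran-2-one
Product: 16 (1R,2R,6R)-2-[(E)-3-(4-methoxybenzyloxy)prop-1-enyl]-2,6-dimethyl-6-(triethylsilyloxy)cyclohex-3-ene-1-carboxylic acid, via bis(triethylsilyl) ketene acetal 14 (not isolated), via triethylsilyl ester 15 (not isolated)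
Conditions: LiN(i-Pr)2 (2.4 equiv), THF, −78 °C; Et3SiCl (3 equiv), Et3N, DMPU, −78 → 23 °C; PhMe, 85 °C; K2CO3, MeOH/H2O, 0 °C, then pH 4
Reagents that add atoms: chlorotriethylsilane, CC[Si](Cl)(CC)CC
Why: Double deprotonation gives the alkoxide–enolate of the δ-lactone, which is O-silylated to ketene acetal 14 and undergoes a suprafacial [3,3]-sigmatropic shift in which O–C13 breaks as C10–C1 forms; this is the lactonic variant of the Ireland–Claisen rearrangement, known for 6-alkenyl δ-lactones, which give cyclohex-3-enecarboxylic acids. The six-membered carbocycle (C1, C10–C14) closes in this concerted shift through a boat, bicyclo[2.2.2]octane-like transition state that the temporary lactone ring enforces, and the ring oxygen leaves as the C9 carboxylate. C10 is set because the new bond must form on the lactone face that carries the alkenyl group, which places H-10 cis to the C11 oxygen that was cis to that group; C1 is set by the Z geometry of C14=C1 within the boat, which places C2 cis to H-10 and Me-15 cis to the carboxyl. The step needs the [3,3] shift to outrun β-elimination of the C11 oxygen and a 1,5-hydrogen shift of the Z-diene; the C11 oxygen is an alkoxide during enolisation and the rearrangement should run below 90 °C, and chair and C-silylation pathways are closed off by the ring.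

**Step 12**
Reactants: 17 1,4-bis(trimethylsilyl)buta-1,3-diyne
Product: 18 5-(trimethylsilyl)penta-2,4-diyn-1-ol
Conditions: MeLi·LiBr (1.0 equiv), THF, 23 °C; (CH2O)n, −78 → 23 °C
Reagents that add atoms: formaldehyde (as paraformaldehyde), C=O
Why: MeLi·LiBr cleaves one C–Si bond to give the lithium diynide, which adds to formaldehyde.

**Step 13**
Reactants: 18 5-(trimethylsilyl)penta-2,4-diyn-1-ol
Product: 19 triethyl{[5-(trimethylsilyl)penta-2,4-diynyl]oxy}silane
Conditions: Et3SiCl, imidazole, CH2Cl2, 0 °C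
Reagents that add atoms: chlorotriethylsilane, CC[Si](Cl)(CC)CC
Why: Standard silylation of a primary alcohol.

**Step 14**
Reactants: 16 (1R,2R,6R)-2-[(E)-3-(4-methoxybenzyloxy)prop-1-enyl]-2,6-dimethyl-6-(triethylsilyloxy)cyclohex-3-ene-1-carboxylic acid; 19 triethyl{[5-(trimethylsilyl)penta-2,4-diynyl]oxy}silane
Product: 21 C9 diynone 1-[(1R,2R,6R)-2-[(E)-3-(4-methoxybenzyloxy)prop-1-enyl]-2,6-dimethyl-6-(triethylsilyloxy)cyclohex-3-enyl]-6-(triethylsilyloxy)hexa-2,4-diyn-1-one, via acid chloride 20 (not isolated)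
Conditions: 16, Me2C=C(Cl)NMe2, CH2Cl2, 0 °C; separately 19, MeLi·LiBr, THF, −78 → 0 °C, then ZnCl2; combine, Pd(PPh3)4 (5 mol%), THF, 0 → 23 °C
Reagents that add atoms: none
Why: The acid chloride is formed under neutral conditions and acylates the alkynylzinc under zerovalent palladium catalysis (Negishi acylation); no amine base is present, so C10 should not epimerise through a ketene.

**Step 15**
Reactants: 21 C9 diynone
Product: 22 (9R)-diynol (C9 carbinol of 21, configured as C9 of 37)
Conditions: Ru[(R,R)-TsDPEN](p-cymene) (2 mol%), i-PrOH, 23 °C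
Reagents that add atoms: none
Why: Noyori transfer hydrogenation of an alkynyl ketone: the alkyne is the directing π group, so the (R,R) catalyst should deliver hydride to give the 9R carbinol irrespective of the bulk of the C10 substituent.

**Step 16**
Reactants: 22 (9R)-diynol
Product: 23 (7E,9S)-enynol (C7=C8 E-alkene, C5≡C6 alkyne retained, free 9-OH)
Conditions: NaAlH2(OCH2CH2OMe)2, THF, −20 → 0 °C
Reagents that add atoms: none
Why: Alkoxide-directed trans-hydroalumination reduces only the alkyne next to the free C9 hydroxyl and should give the E-alkene; the silyl-protected propargylic end is not reduced.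

**Step 17**
Reactants: 23 (7E,9S)-enynol
Product: 24 (7R,8R,9R)-7,8-epoxy-9-ol (trans-epoxide anti to 9-OH)
Conditions: Ti(Oi-Pr)4 (1.1 equiv), D-(−)-diisopropyl tartrate (1.3 equiv), t-BuOOH (2 equiv), 4 Å MS, CH2Cl2, −20 °C
Reagents that add atoms: tert-butyl hydroperoxide, CC(C)(C)OO
Why: Sharpless epoxidation of a secondary E-allylic alcohol in its matched (fast-reacting) pairing with D-tartrate should give the erythro trans-epoxide; no other allylic alcohol is present.

**Step 18**
Reactants: 24 (7R,8R,9R)-7,8-epoxy-9-ol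
Product: 25 C9 triethylsilyl ether of 24
Conditions: Et3SiOTf, 2,6-lutidine, CH2Cl2, −78 °C
Reagents that add atoms: triethylsilyl trifluoromethanesulfonate, CC[Si](CC)(CC)OS(=O)(=O)C(F)(F)F
Why: Silyl triflate silylates the hindered secondary alcohol without opening the epoxide.

**Step 19**
Reactants: 25 C9 triethylsilyl ether of 24
Product: 26 C7 acrylate C8 alcohol (epoxide opened at C7 with inversion)
Conditions: CH2=CHCO2H (5 equiv), Cs2CO3 (1 equiv), BHT, DMF, 60 °C
Reagents that add atoms: acrylic acid, C=CC(=O)O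
Why: SN2 opening of the alkynyl epoxide by carboxylate at the propargylic carbon C7, which is both activated and remote from the bulky C9 substituent, should invert C7 to the configuration of 37; the excess acid buffers against acyl and silyl migration.

**Step 20**
Reactants: 26 C7 acrylate C8 alcohol
Product: 27 C8 ketone (α-acryloyloxy ketone)
Conditions: Dess–Martin periodinane, NaHCO3, CH2Cl2, 0 → 23 °C
Reagents that add atoms: none
Why: Buffered Dess–Martin oxidation of the secondary alcohol does not disturb the acidic C7 stereocentre.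

**Step 21**
Reactants: 27 C8 ketone
Product: 28 β-hydroxy-γ-lactone (C7–O–C19(=O)–C17(Me)–C8(OH), configured as in 37)
Conditions: Cu(OAc)2·H2O (5 mol%), rac-BINAP (5 mol%), (HMe2Si)2O (1 equiv), THF, 0 → 23 °C; aq. NH4F
Reagents that add atoms: none
Why: Copper hydride reduces the acrylate 1,4 to a Z copper enolate that adds to the C8 ketone through a chelated closed transition state (reductive aldol cyclisation of the Lam/Chiu type); placing C6 anti to C9 should put 8-OH cis to C6, and the Z enolate should put Me-18 cis to 8-OH.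

**Step 22**
Reactants: 28 β-hydroxy-γ-lactone
Product: 30 C12 enone of 28, via C12 allylic alcohol 29 (not isolated)
Conditions: SeO2 (0.5 equiv), t-BuOOH, CH2Cl2, 23 °C; then Dess–Martin periodinane, NaHCO3, CH2Cl2
Reagents that add atoms: selenium dioxide, O=[Se]=O; tert-butyl hydroperoxide, CC(C)(C)OO
Why: The SeO2 ene reaction and [2,3] shift can occur only at C12 for C13=C14 (C1 is quaternary), the C2=C3 alkene is deactivated by its allylic ether oxygen and neopentyl position, and oxidation of the allylic alcohol gives the enone whatever its C12 configuration.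

**Step 23**
Reactants: 30 C12 enone
Product: 31 C4 allylic alcohol (4-methoxybenzyl group removed)
Conditions: DDQ, CH2Cl2/pH 7 buffer, 0 °C
Reagents that add atoms: none
Why: Oxidative cleavage of the 4-methoxybenzyl ether; silyl ethers, lactone and enone tolerate buffered DDQ.

**Step 24**
Reactants: 31 C4 allylic alcohol
Product: 32 C4 allylic acetate
Conditions: Ac2O, pyridine, DMAP (cat.), CH2Cl2, 0 °C
Reagents that add atoms: acetic anhydride, CC(=O)OC(C)=O
Why: Acetylation of the primary allylic alcohol; the tertiary 8-OH is inert under these conditions.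

**Step 25**
Reactants: 32 C4 allylic acetate
Product: 33 alkyne tetraol (free 8-, 9-, 11- and 16-OH, C4 acetate)
Conditions: HF·pyridine, pyridine/THF, 0 → 23 °C
Reagents that add atoms: none
Why: Buffered fluoride cleaves all three triethylsilyl ethers; the acetate, lactone and enone should survive.

**Step 26**
Reactants: 33 alkyne tetraol
Product: 34 (5Z)-5-tributylstannyl alkene (Sn on C5 cis to C7, H on C6)
Conditions: [Cp*RuCl]4 (2.5 mol%), Bu3SnH (1.1 equiv), CH2Cl2, 23 °C
Reagents that add atoms: tributyltin hydride, CCCC[SnH](CCCC)CCCC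
Why: Ruthenium-catalysed trans-hydrostannation directed by the free propargylic hydroxyl (Fürstner type) should put tin on C5 and hydrogen trans on C6, which fixes the C5=C6 geometry.

**Step 27**
Reactants: 34 (5Z)-5-tributylstannyl alkene
Product: 35 macrocyclic tetraol (2,3-deoxy-9,11,16-tris-deacetyl 37 with a 2E alkene)
Conditions: Pd2(dba)3 (10 mol%), AsPh3 (40 mol%), LiCl (3 equiv), DMF, 1 mM, 50 °C
Reagents that add atoms: none
Why: Palladium-catalysed Stille coupling of an allylic acetate with an alkenylstannane, run intramolecularly at high dilution: ionisation gives the syn π-allyl, and transmetalation and reductive elimination at the unhindered terminus C4 should close the ten-membered ring with retention of both alkene geometries.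

**Step 28**
Reactants: 35 macrocyclic tetraol
Product: 36 (2E)-alkene triacetate (2,3-deoxy 37)
Conditions: Ac2O, Et3N, DMAP, CH2Cl2, 23 °C
Reagents that add atoms: acetic anhydride, CC(=O)OC(C)=O
Why: DMAP-catalysed acetylation of the primary C16, secondary C9 and tertiary C11 hydroxyls; the tertiary 8-OH, flanked by three branched carbons, is not expected to react.

**Step 29**
Reactants: 36 (2E)-alkene triacetate
Product: 37 CNP0226792.2 (target)
Conditions: dimethyldioxirane, acetone, −20 → 0 °C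
Reagents that add atoms: dimethyldioxirane, CC1(C)OO1
Why: The strained E-alkene C2=C3 is the only alkene not deactivated by a carbonyl or allylic acyloxy groups; dimethyldioxirane should add to its outer face and give the trans-epoxide stereospecifically, which is 2R,3R if the ring strap (C4 and C10) lies over the Re face of C2, as the natural epoxide suggests.

**Compound list**
1 | but-2-yn-1-ol | CC#CCO | starting material
2 | (Z)-3-iodobut-2-en-1-ol | C/C(I)=C/CO | intermediate
3 | (E)-3-(tributylstannyl)prop-2-en-1-ol | OC/C=C/[Sn](CCCC)(CCCC)CCCC | starting material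
4 | (E)-tributyl[3-(4-methoxybenzyloxy)prop-1-enyl]stannane | COc1ccc(COC/C=C/[Sn](CCCC)(CCCC)CCCC)cc1 | intermediate
5 | (2Z,4E)-6-(4-methoxybenzyloxy)-3-methylhexa-2,4-dien-1-ol | OC/C=C(C)\C=C\COCc1ccc(OC)cc1 | intermediate
6 | (2Z,4E)-6-(4-methoxybenzyloxy)-3-methylhexa-2,4-dienal | O=C/C=C(C)\C=C\COCc1ccc(OC)cc1 | intermediate
7 | methyl 3-methylbut-2-enoate | COC(=O)C=C(C)C | starting material
8 | tert-butyl[(1-methoxy-3-methylbuta-1,3-dienyl)oxy]dimethylsilane | COC(O[Si](C)(C)C(C)(C)C)=CC(C)=C | intermediate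
9 | methyl (2E,5R,6Z,8E)-5-hydroxy-10-(4-methoxybenzyloxy)-3,7-dimethyldeca-2,6,8-trienoate | COC(=O)/C=C(\C)C[C@@H](O)/C=C(C)\C=C\COCc1ccc(OC)cc1 | intermediate
10 | (2E,5R,6Z,8E)-10-(4-methoxybenzyloxy)-3,7-dimethyldeca-2,6,8-triene-1,5-diol | OC/C=C(\C)C[C@@H](O)/C=C(C)\C=C\COCc1ccc(OC)cc1 | intermediate
11 | [(2R,3R)-3-[(2R,3Z,5E)-2-hydroxy-7-(4-methoxybenzyloxy)-4-methylhepta-3,5-dienyl]-3-methyloxiran-2-yl]methanol | OC[C@H]1O[C@]1(C)C[C@@H](O)/C=C(C)\C=C\COCc1ccc(OC)cc1 | intermediate
12 | (3S,5R,6Z,8E)-10-(4-methoxybenzyloxy)-3,7-dimethyldeca-6,8-diene-1,3,5-triol | OCC[C@](C)(O)C[C@@H](O)/C=C(C)\C=C\COCc1ccc(OC)cc1 | intermediate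
13 | (4R,6R)-4-hydroxy-6-[(1Z,3E)-5-(4-methoxybenzyloxy)-2-methylpenta-1,3-dienyl]-4-methyltetrahydropyran-2-one | C[C@]1(O)CC(=O)O[C@@H](/C=C(C)\C=C\COCc2ccc(OC)cc2)C1 | intermediate
14 | bis(triethylsilyl) ketene acetal of 13 (C9 O-silyl enol ether, C11 silyl ether) | CC[Si](CC)(CC)OC1=C[C@](C)(O[Si](CC)(CC)CC)C[C@H](/C=C(C)\C=C\COCc2ccc(OC)cc2)O1 | intermediate
15 | triethylsilyl ester of 16 | CC[Si](CC)(CC)OC(=O)[C@@H]1[C@](C)(C=CC[C@@]1(C)O[Si](CC)(CC)CC)/C=C/COCc1ccc(OC)cc1 | intermediate
16 | (1R,2R,6R)-2-[(E)-3-(4-methoxybenzyloxy)prop-1-enyl]-2,6-dimethyl-6-(triethylsilyloxy)cyclohex-3-ene-1-carboxylic acid (ring C1 = C10, ring C2 = C1, ring C6 = C11 of the target) | OC(=O)[C@@H]1[C@](C)(C=CC[C@@]1(C)O[Si](CC)(CC)CC)/C=C/COCc1ccc(OC)cc1 | intermediate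
17 | 1,4-bis(trimethylsilyl)buta-1,3-diyne | C[Si](C)(C)C#CC#C[Si](C)(C)C | starting material
18 | 5-(trimethylsilyl)penta-2,4-diyn-1-ol | C[Si](C)(C)C#CC#CCO | intermediate
19 | triethyl{[5-(trimethylsilyl)penta-2,4-diynyl]oxy}silane | C[Si](C)(C)C#CC#CCO[Si](CC)(CC)CC | intermediate
20 | acid chloride of 16 | ClC(=O)[C@@H]1[C@](C)(C=CC[C@@]1(C)O[Si](CC)(CC)CC)/C=C/COCc1ccc(OC)cc1 | intermediate
21 | C9 diynone: 1-[(1R,2R,6R)-2-[(E)-3-(4-methoxybenzyloxy)prop-1-enyl]-2,6-dimethyl-6-(triethylsilyloxy)cyclohex-3-enyl]-6-(triethylsilyloxy)hexa-2,4-diyn-1-one | CC[Si](CC)(CC)OCC#CC#CC(=O)[C@@H]1[C@](C)(C=CC[C@@]1(C)O[Si](CC)(CC)CC)/C=C/COCc1ccc(OC)cc1 | intermediate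
22 | (9R)-diynol: C9 carbinol of 21, configured as C9 of 37 | CC[Si](CC)(CC)OCC#CC#C[C@H](O)[C@@H]1[C@](C)(C=CC[C@@]1(C)O[Si](CC)(CC)CC)/C=C/COCc1ccc(OC)cc1 | intermediate
23 | (7E,9S)-enynol: C7=C8 E-alkene, C5≡C6 alkyne, free 9-OH | CC[Si](CC)(CC)OCC#C/C=C/[C@H](O)[C@@H]1[C@](C)(C=CC[C@@]1(C)O[Si](CC)(CC)CC)/C=C/COCc1ccc(OC)cc1 | intermediate
24 | (7R,8R,9R)-7,8-epoxy-9-ol: trans-epoxide of 23, anti to 9-OH | CC[Si](CC)(CC)OCC#C[C@H]1O[C@@H]1[C@H](O)[C@@H]2[C@](C)(C=CC[C@@]2(C)O[Si](CC)(CC)CC)/C=C/COCc1ccc(OC)cc1 | intermediate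
25 | C9 triethylsilyl ether of 24 | CC[Si](CC)(CC)OCC#C[C@H]1O[C@@H]1[C@H](O[Si](CC)(CC)CC)[C@@H]2[C@](C)(C=CC[C@@]2(C)O[Si](CC)(CC)CC)/C=C/COCc1ccc(OC)cc1 | intermediate
26 | C7 acrylate C8 alcohol: 25 opened at C7 with inversion, C7 as in 37 | CC[Si](CC)(CC)OCC#C[C@H](OC(=O)C=C)[C@H](O)[C@H](O[Si](CC)(CC)CC)[C@@H]1[C@](C)(C=CC[C@@]1(C)O[Si](CC)(CC)CC)/C=C/COCc1ccc(OC)cc1 | intermediate
27 | C8 ketone of 26 (α-acryloyloxy ketone) | CC[Si](CC)(CC)OCC#C[C@H](OC(=O)C=C)C(=O)[C@H](O[Si](CC)(CC)CC)[C@@H]1[C@](C)(C=CC[C@@]1(C)O[Si](CC)(CC)CC)/C=C/COCc1ccc(OC)cc1 | intermediate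
28 | β-hydroxy-γ-lactone: C7–O–C19(=O)–C17(Me)–C8(OH) closed, C7, C8, C9, C17 as in 37 | CC[Si](CC)(CC)OCC#C[C@@H]1OC(=O)[C@H](C)[C@@]1(O)[C@H](O[Si](CC)(CC)CC)[C@@H]2[C@](C)(C=CC[C@@]2(C)O[Si](CC)(CC)CC)/C=C/COCc1ccc(OC)cc1 | intermediate
29 | C12 allylic alcohol of 28 (either C12 epimer) | CC[Si](CC)(CC)OCC#C[C@@H]1OC(=O)[C@H](C)[C@@]1(O)[C@H](O[Si](CC)(CC)CC)[C@@H]2[C@](C)(C=CC(O)[C@@]2(C)O[Si](CC)(CC)CC)/C=C/COCc1ccc(OC)cc1 | intermediate
30 | C12 enone of 28 | CC[Si](CC)(CC)OCC#C[C@@H]1OC(=O)[C@H](C)[C@@]1(O)[C@H](O[Si](CC)(CC)CC)[C@@H]2[C@](C)(C=CC(=O)[C@@]2(C)O[Si](CC)(CC)CC)/C=C/COCc1ccc(OC)cc1 | intermediate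
31 | C4 allylic alcohol: 30 without the 4-methoxybenzyl group | CC[Si](CC)(CC)OCC#C[C@@H]1OC(=O)[C@H](C)[C@@]1(O)[C@H](O[Si](CC)(CC)CC)[C@@H]2[C@](C)(C=CC(=O)[C@@]2(C)O[Si](CC)(CC)CC)/C=C/CO | intermediate
32 | C4 allylic acetate of 31 | CC[Si](CC)(CC)OCC#C[C@@H]1OC(=O)[C@H](C)[C@@]1(O)[C@H](O[Si](CC)(CC)CC)[C@@H]2[C@](C)(C=CC(=O)[C@@]2(C)O[Si](CC)(CC)CC)/C=C/COC(C)=O | intermediate
33 | alkyne tetraol: free 8-, 9-, 11- and 16-OH, C4 acetate | OCC#C[C@@H]1OC(=O)[C@H](C)[C@@]1(O)[C@H](O)[C@@H]2[C@](C)(C=CC(=O)[C@@]2(C)O)/C=C/COC(C)=O | intermediate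
34 | (5Z)-5-tributylstannyl alkene: Sn on C5 cis to C7 | OC/C([Sn](CCCC)(CCCC)CCCC)=C/[C@@H]1OC(=O)[C@H](C)[C@@]1(O)[C@H](O)[C@@H]2[C@](C)(C=CC(=O)[C@@]2(C)O)/C=C/COC(C)=O | intermediate
35 | macrocyclic tetraol: 2,3-deoxy-9,11,16-tris-deacetyl 37, (2E,5E)-diene in the ten-membered ring | OC/C1=C/[C@@H]2OC(=O)[C@H](C)[C@@]2(O)[C@H](O)[C@@H]2[C@](C)(C=CC(=O)[C@@]2(C)O)/C=C/C1 | intermediate
36 | (2E)-alkene triacetate: 2,3-deoxy 37 | CC(=O)OC/C1=C/[C@@H]2OC(=O)[C@H](C)[C@@]2(O)[C@H](OC(C)=O)[C@@H]2[C@](C)(C=CC(=O)[C@@]2(C)OC(C)=O)/C=C/C1 | intermediate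
37 | CNP0226792.2, (1S,2R,3R,5E,7S,8S,9R,10S,11S,17R) in briarane numbering | CC(=O)OC/C1=C/[C@@H]2OC(=O)[C@H](C)[C@@]2(O)[C@H](OC(C)=O)[C@@H]2[C@](C)(C=CC(=O)[C@@]2(C)OC(C)=O)[C@H]2O[C@@H]2C1 | target

**Step count**
Total steps: 29. Longest linear sequence: 25 (steps 1, 3, 4, 6–11, 14–29); steps 2, 5, 12 and 13 prepare coupling partners.

**Steps most likely to fail**

Step 27 (macrocyclic Stille coupling). Transmetalation from the hindered 1,1-disubstituted alkenylstannane may be slow, so that protodestannylation and intermolecular coupling outrun closure of the strained ten-membered ring. Fallback: setting out from 34, a palladium-free copper-mediated allylation (allyl bromide, Cu thiophene-2-carboxylate, NMP, 0 °C), which leaves the C4 acetate untouched, should give the C5-allyl triene F1. Ring-closing metathesis (second-generation Hoveyda–Grubbs catalyst, PhMe, 80 °C, 1 mM) between the terminal allyl alkene and the C2=C3 alkene, with loss of allyl acetate, then comes back to the route at 35.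

Step 29 (epoxidation). The facial selectivity is set by the ring conformation and cannot be overridden by an external oxidant if the ring strap covers the face that must be attacked; site selectivity against C5=C6 may also be incomplete. Fallback: setting out from 35, selective acetylation of the primary C16 hydroxyl (Ac2O, 2,4,6-collidine, −40 °C) gives the 16-monoacetate F2. Epoxidation with VO(acac)2 and t-BuOOH, directed by the bishomoallylic C9 hydroxyl, delivers oxygen to C2=C3 from the strap side and gives the epoxy triol F3. Acetylation (Ac2O, Et3N, DMAP) then comes back to the route at 37.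

Step 11 (dianionic lactone Claisen). Incomplete O-silylation of the tertiary alkoxide, or β-elimination or retro-aldol of the lactone dianion, may intervene before the rearrangement. Fallback: setting out from 13, the tertiary hydroxyl is silylated first (Et3SiOTf, 2,6-lutidine) to the C11 triethylsilyl ether F4. Internal-quench enolisation (LiN(i-Pr)2 added to F4 and Et3SiCl at −100 °C) then gives ketene acetal 14 without a free enolate; this rearranges and is hydrolysed as in step 11, coming back to the route at 16.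

**Further compounds**
F1 | step 27 | C5-allyl triene: 34 with the tributylstannyl group replaced by prop-2-enyl | OC/C(CC=C)=C/[C@@H]1OC(=O)[C@H](C)[C@@]1(O)[C@H](O)[C@@H]2[C@](C)(C=CC(=O)[C@@]2(C)O)/C=C/COC(C)=O
F2 | step 29 | 16-monoacetate of 35 | CC(=O)OC/C1=C/[C@@H]2OC(=O)[C@H](C)[C@@]2(O)[C@H](O)[C@@H]2[C@](C)(C=CC(=O)[C@@]2(C)O)/C=C/C1
F3 | step 29 | (2R,3R)-epoxide of F2 (9,11-bis-deacetyl 37) | CC(=O)OC/C1=C/[C@@H]2OC(=O)[C@H](C)[C@@]2(O)[C@H](O)[C@@H]2[C@](C)(C=CC(=O)[C@@]2(C)O)[C@H]2O[C@@H]2C1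
F4 | step 11 | C11 triethylsilyl ether of 13 | CC[Si](CC)(CC)O[C@@]1(C)CC(=O)O[C@@H](/C=C(C)\C=C\COCc2ccc(OC)cc2)C1
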